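## Analysis of the target

Compound 17 is a flavone: a benzo-fused 4-pyranone in which ring A is fused to ring C through C4a–C8a, with a 2,5-dimethoxyphenyl ring B on C2. It has no stereocentre, so the problem is one of constitution only: where the oxygens sit and which one stays unmethylated. Ring A is pentasubstituted, with the free hydroxyl on C5, hydrogen on C6 and methoxyls on C7 and C8. This 5,7,8 pattern is easily confused with the 5,6,7 pattern whenever a synthesis passes through a ring A with two free oxygens flanking the acyl carbon. The C5 hydroxyl is hydrogen-bonded to the C4 carbonyl, which makes it the least nucleophilic oxygen and makes its methyl ether the one a chelating Lewis acid removes first. The sensitive points are the two electron-rich arenes (C6 lies between two oxygen-bearing carbons and is strongly nucleophilic), the methyl ethers under strong acid, and, in any reduced precursor, the enol ether O1–C2=C3. The difficulty is to close ring C with O1 on the correct ring A carbon and the aryl group on C2 without exposing these rings to harsh electrophiles or oxidants. The strategy rests on the fusion of ring C at C4a–C8a to a phenol ring whose oxygen is O1: once C4 is a methylene, O1–C8a–C4a–C4 is an ortho-quinone methide and C2–C3 an arylalkyne, so ring C is a [4+2] adduct of two simple aromatic fragments.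

## Retrosynthetic reasoning

**17 to 15.** The last bond cut is the O–CH3 bond at C5. Of the five methyl ethers in 15, only this one is peri to the C4 carbonyl, so chelation-controlled cleavage can single it out. Keeping the C5 oxygen methylated until the end also means every earlier ring A intermediate has one phenolic oxygen only. The forward step must remove one methyl group out of five.

**15 to 13.** The C4 carbonyl is taken back to a methylene; no skeletal bond is cut. In 13, C4 is benzylic to ring A and allylic to the C2=C3 enol ether, so it holds the weakest C–H bonds of the molecule and a radical peroxidation should find it. The gain is that ring C at this oxidation level is a cycloadduct; the price is one oxidation after ring closure.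

**13 to 9 and 11.** This is the key disconnection: C3–C4 and O1–C2 are cut together. It divides 13 into salicyl alcohol 9 (ring A with C4 and O1) and alkyne 11 (ring B with C2 and C3), two fragments of equal size. The cut is made here and not at C4–C4a or O1–C8a because both bonds can form in one polar event whose regiochemistry is set by charge: the methide carbon of quinone methide 12 is the electrophile and the alkyne terminus the nucleophile. The forward reaction must ionise 9 to 12 with a catalytic amount of acid and have 12 captured by 11 faster than by another arene.

**9 to 8 to 7.** The hydroxymethyl group of 9 comes from aldehyde 8 by hydride reduction. Aldehyde 8 comes from phenol 7 by cutting the bond between the formyl carbon and the ring, the future C4–C4a bond. In 7 one of the two ortho carbons already bears a methoxyl, so a phenoxide-directed ortho-formylation has a single site. Compound 9 is made last and used at once because it is acid-labile.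

**7 to 4 to 3 to 1.** The phenolic C–O bond of 7 is traced to the C–Br bond of 4 (ipso-hydroxylation by lithiation, borylation and oxidation). The methyl ether of 4 is traced to phenol 3, and the C–O bond of 3 to the formyl group of 1 (Baeyer–Villiger oxidation). In 1 the four substituents already stand in the required relation: bromine marks the future O1 and the formyl carbon marks the future C5 oxygen. No regiochemical decision is therefore left in the construction of ring A. A shorter access that would unmask the phenol by cleaving one of two ortho methyl ethers beside a formyl group was not used, because it would bring a regiochemical question into the precursor synthesis.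

**11 to 10.** The terminal alkyne carbon is removed, leaving aldehyde 10; the forward step is a one-carbon Seyferth–Gilbert homologation.

## Alternatives that were turned down

**Alternative 1:** The disconnection is the C7–C8 bond of ring A, with rings B and C already in place.
- Precursor: methyl 3-[6-(2,5-dimethoxyphenyl)-2-(methoxymethyl)-4-oxo-4H-pyran-3-yl]-3-oxopropanoate A1. Its β-ketoester arm holds C5, C6 and C7, and its methoxymethyl group is C8.
- Forward key step: an excess of LDA deprotonates the β-ketoester and then the methoxymethyl group, which is vinylogously acidified by the pyranone carbonyl and the C5 ketone. The C8 carbanion adds to the ester carbon, methoxide leaves, and double enolisation gives 2-(2,5-dimethoxyphenyl)-5,7-dihydroxy-8-methoxy-4H-chromen-4-one A2. Methylation of the C7 hydroxyl, the only non-chelated one, would finish 17.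
- For: C4 is a carbonyl from the start and the ring A oxygen pattern is written into the chain. The C5 hydroxyl emerges free and is told apart from the C7 hydroxyl by its hydrogen bond. Neither a C–H oxidation nor an ether cleavage is needed, and on these two points it is stronger than the chosen route.
- Against: A1 is a 4-pyranone with three different carbon substituents, and its regiocontrolled assembly alone should need more steps than the chosen route needs to reach 9. The first deprotonation makes the β-ketoester an enolate and so deactivates the very ester carbonyl that must be attacked. An α-methoxy carbanion is a reluctant nucleophile, and 4-pyranones are opened by strong bases and by the methoxide set free.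
- Comparison: the chosen strategy takes both aromatic rings ready-made and puts its one uncertain bond formation into a catalytic union of two small fragments. It gives up the C4 oxidation level and the free C5 hydroxyl, which cost two steps after ring closure.

**Alternative 2:** The disconnection is O1–C8a, with ring A raised to the quinone level so that C8a becomes an electrophile.
- Precursor: 1-(3,6-dihydroxy-2,4-dimethoxyphenyl)-3-(2,5-dimethoxyphenyl)propane-1,3-dione A3.
- Forward key step: Ag2O oxidises A3 to the acylquinone 2-[3-(2,5-dimethoxyphenyl)-3-oxopropanoyl]-3,5-dimethoxycyclohexa-2,5-diene-1,4-dione A4. Its methoxy-bearing C8a is the β-carbon of both the C5 and the C4 carbonyl. The enol oxygen of the diketone adds there in a 6-endo-trig fashion and methoxide is expelled, giving 2-(2,5-dimethoxyphenyl)-7-methoxy-4H-chromene-4,5,8-trione A5. Reduction of the quinone with Na2S2O4 and methylation of the non-chelated C8 hydroxyl would give 17.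
- For: the C4 carbonyl and the free C5 hydroxyl arrive without C–H oxidation or ether cleavage. The ring closure is a polar addition–elimination with fixed regiochemistry and is arguably more certain than the capture of 12 by an alkyne.
- Against: A3 carries five different substituents on one ring, including two para hydroxyls, and its preparation plus the diketone assembly is long. Ring A is oxidised and reduced again only to activate C8a, two steps that form no skeletal bond. 2-Acylquinones such as A4 are among the most electrophilic quinones and add water, alcohols or the diketone carbon of a second molecule. The 5,8-hydroquinone to be methylated at the end is air-sensitive.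
- Comparison: the number of steps after ring closure is the same (two), but the way to the precursor is longer and more delicate. The chosen strategy has no redox cycling of ring A, and its two precursors are each reached by standard aromatic chemistry.

**Alternative 3:** The disconnection is C4–C4a.
- Precursor: phenol 7 of the chosen route would be added to methyl 3-(2,5-dimethoxyphenyl)prop-2-ynoate A6 and the ester saponified to (2Z)-3-(2,5-dimethoxyphenyl)-3-(2,3,5-trimethoxyphenoxy)prop-2-enoic acid A7.
- Forward key step: P2O5 in CH3SO3H turns the acid into a mixed anhydride or acylium ion. This acylates the one free ortho carbon of the aryloxy ring, which is activated by an ortho and a para methoxyl, and closes ring C. The product, 2-(2,5-dimethoxyphenyl)-5,7,8-trimethoxy-4H-chromen-4-one A8, is the same compound as 15.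
- For: it uses the same phenol 7 and reaches the flavone in three steps from it where the chosen route needs four. It delivers C4 at the right oxidation level and so avoids the least secure step of the chosen route, and the position of O1 is equally unambiguous. The total step count is the same, but the longest linear sequence is one step shorter. On these points it is the stronger plan.
- Against: only the Z acid, with carboxyl cis to the aryloxy group, can close ring C. The E isomer presents the acylium to ring B and leads towards an indenone, and conjugate addition of a hindered phenoxide to A6 does not guarantee the geometry. A7 is a vinylogous carbonate: its acylium is stabilised and weakly electrophilic, and in hot strong acid it can revert to 7 by retro-addition or hydrolysis. A stoichiometric sulfonic acid medium meets five methyl ethers and two activated rings, so sulfonylation, ether cleavage and intermolecular acylation at the carbon between the two ring A methoxyls are foreseeable losses.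
- Comparison: the chosen strategy accepts one more step on the main line and a C–H oxidation. In return, ring closure is catalytic and near-neutral, geometry plays no part because the alkyne is linear, and the sensitive rings never meet a stoichiometric strong acid.

Key step: step 7

Remark on the chemistry: 1 and 10 are taken as commercial. The target has no stereocentre; intermediate 14 and fallback compounds F3 and F5 each have one stereocentre and would form as racemates, which is of no consequence.

## Route

Step 1
Reactants: 1 3-bromo-4,5-dimethoxybenzaldehyde
Product: 3 3-bromo-4,5-dimethoxyphenol, via 3-bromo-4,5-dimethoxyphenyl formate 2 (not isolated)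
Conditions: mCPBA, CH2Cl2, 0 °C → rt; aq. NaHCO3 wash; then Et3N (cat.), MeOH, rt
Reagents that add atoms: mCPBA (3-chloroperoxybenzoic acid), OOC(=O)c1cccc(Cl)c1
Why: Baeyer–Villiger oxidation; in the Criegee adduct the aryl group, made migration-prone by the methoxyl para to the formyl group, should shift in preference to hydride and give formate 2, which methanolysis cleaves to the phenol. The aryl bromide and the methyl ethers are inert to the peracid.

Step 2
Reactants: 3 3-bromo-4,5-dimethoxyphenol
Product: 4 1-bromo-2,3,5-trimethoxybenzene
Conditions: MeI, K2CO3, acetone, reflux
Reagents that add atoms: iodomethane, CI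
Why: Williamson O-methylation of the only acidic site; the phenoxide is the sole nucleophile present, so no selectivity question arises.

Step 3
Reactants: 4 1-bromo-2,3,5-trimethoxybenzene
Product: 7 2,3,5-trimethoxyphenol, via 2,3,5-trimethoxyphenyllithium 5 (not isolated), via dimethyl (2,3,5-trimethoxyphenyl)boronate 6 (not isolated)
Conditions: n-BuLi, THF, −78 °C; B(OMe)3, −78 °C → rt; then AcOH, 30% aq. H2O2, 0 °C → rt; Na2SO3 quench
Reagents that add atoms: hydrogen peroxide, OO (the phenolic oxygen of 7); n-butyllithium, [Li]CCCC (the lithium of 5); trimethyl borate, COB(OC)OC (the B(OMe)2 group of 6)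
Why: Bromine–lithium exchange at −78 °C is faster than any ortho-lithiation, borate trapping gives 6, and peroxide induces the 1,2-shift of the aryl group from boron to oxygen (ipso-hydroxylation), so the hydroxyl should end exactly where the bromine was. The oxidant is kept near stoichiometric and quenched to spare the electron-rich phenol.

Step 4
Reactants: 7 2,3,5-trimethoxyphenol
Product: 8 2-hydroxy-3,4,6-trimethoxybenzaldehyde
Conditions: (CH2O)n, MgCl2, Et3N, MeCN, reflux; dilute aq. HCl work-up
Reagents that add atoms: paraformaldehyde (reacting as formaldehyde), C=O
Why: Magnesium-mediated ortho-formylation (Casnati–Skattebøl); the magnesium phenoxide delivers formaldehyde to the ortho carbon through a six-membered chelate and a second formaldehyde takes up hydride to raise the hydroxymethyl group to the aldehyde. Only one ortho carbon of 7 is free and the chelate mechanism does not reach the para carbon, so a single aldehyde is expected.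

Step 5
Reactants: 8 2-hydroxy-3,4,6-trimethoxybenzaldehyde
Product: 9 2-(hydroxymethyl)-3,5,6-trimethoxyphenol
Conditions: NaBH4, THF–MeOH, 0 °C, short reaction time; pH 7 buffer work-up, used crude in step 7
Reagents that add atoms: none
Why: Borohydride 1,2-reduction of an aryl aldehyde; the temperature is kept low and the work-up neutral because this electron-rich salicyl alcohol ionises easily and must not meet acid before the key step.

Step 6
Reactants: 10 2,5-dimethoxybenzaldehyde
Product: 11 2-ethynyl-1,4-dimethoxybenzene
Conditions: dimethyl (1-diazo-2-oxopropyl)phosphonate, K2CO3, MeOH, rt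
Reagents that add atoms: dimethyl (1-diazo-2-oxopropyl)phosphonate (Ohira–Bestmann reagent), COP(=O)(OC)C(=[N+]=[N-])C(C)=O
Why: Seyferth–Gilbert homologation in the Ohira–Bestmann variant; methoxide deacylates the reagent, the diazophosphonate anion olefinates the aldehyde in Horner–Wadsworth–Emmons fashion, and loss of N2 followed by a 1,2-hydrogen shift of the alkylidene carbene should give the terminal alkyne. A non-enolisable aryl aldehyde is the ideal substrate.

Step 7
Reactants: 9 2-(hydroxymethyl)-3,5,6-trimethoxyphenol; 11 2-ethynyl-1,4-dimethoxybenzene
Product: 13 2-(2,5-dimethoxyphenyl)-5,7,8-trimethoxy-4H-chromene, via 2,3,5-trimethoxy-6-methylidenecyclohexa-2,4-dien-1-one 12 (not isolated)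
Conditions: FeCl3 (10 mol %), 11 (3 equiv), 4 Å MS, ClCH2CH2Cl, 0 °C → rt, slow addition of 9; Et3N quench, Et3N-deactivated silica
Reagents that add atoms: none
Why: FeCl3 binds the benzylic hydroxyl of 9 and ionises it; the cation is stabilised by the ortho and para methoxyls (future C5 and C7) and by the ortho hydroxyl, and loss of the phenolic proton makes it the ortho-quinone methide 12. The unsubstituted terminus of alkyne 11 attacks the exocyclic methide carbon (C3–C4), which puts the developing charge on the aryl-bearing carbon as an α-aryl vinyl cation supported by the ortho methoxyl of ring B. The ring A oxygen then closes on that carbon (O1–C2); overall this is an inverse-electron-demand oxa-[4+2] cycloaddition with 12 as the 1-oxadiene, and seen stepwise the six-membered ring C closes by 6-endo-dig capture of the vinyl cation. The closest known reaction type is the Lewis-acid-catalysed benzylation–cyclisation of ortho-hydroxybenzyl alcohols with arylalkynes to 2-aryl-4H-chromenes. No stereocentre is formed. Regiochemistry (aryl on C2, O1 on C8a) follows from the polarity of 12 and of the alkyne and from the single phenolic oxygen of 9. Chemoselectivity for the alkyne over Friedel–Crafts attack by the nucleophilic ring carbon para to the hydroxyl of a second molecule of 9 (C6 of 13) is secured by low acid loading, excess 11 and slow addition of 9. Water is the only by-product and is held by the sieves, and the amine quench protects the enol ether of 13.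

Step 8
Reactants: 13 2-(2,5-dimethoxyphenyl)-5,7,8-trimethoxy-4H-chromene
Product: 15 2-(2,5-dimethoxyphenyl)-5,7,8-trimethoxy-4H-chromen-4-one, via 4-(tert-butylperoxy)-2-(2,5-dimethoxyphenyl)-5,7,8-trimethoxy-4H-chromene 14 (not isolated)
Conditions: t-BuOOH (5 equiv, decane solution), CuI (10 mol %), MeCN, 50 °C
Reagents that add atoms: tert-butyl hydroperoxide, CC(C)(C)OO
Why: Copper-catalysed hydroperoxide oxidation of an activated methylene, the reaction type long used to turn xanthenes and other benzo-fused 4H-pyrans into their ketones; the C4–H bonds are benzylic and allylic to an enol ether and are the weakest in 13. Peroxidation at C4 gives 14, which should lose tert-butanol in a Kornblum–DeLaMare-type elimination to give the conjugated pyranone, the thermodynamic sink of the system.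

Step 9
Reactants: 15 2-(2,5-dimethoxyphenyl)-5,7,8-trimethoxy-4H-chromen-4-one
Product: 17 5-hydroxy-2-(2,5-dimethoxyphenyl)-7,8-dimethoxy-4H-chromen-4-one, via 5-(dichloroboryloxy)-2-(2,5-dimethoxyphenyl)-7,8-dimethoxy-4H-chromen-4-one 16 (not isolated)
Conditions: BCl3 (1.5 equiv), CH2Cl2, −78 → 0 °C; then dilute aq. HCl, rt
Reagents that add atoms: boron trichloride, ClB(Cl)Cl (the BCl2 group of 16; no heavy atom is added to 17)
Why: Chelation-directed Lewis acid ether cleavage; BCl3 binds the C4 carbonyl and only the peri C5 methoxyl can close a six-membered boron chelate, so chloride should remove that methyl group alone and give 16, which aqueous acid hydrolyses to 17. The other four methyl ethers lack this assistance and should survive at low temperature with a small excess of reagent.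

## Compound list

1 | 3-bromo-4,5-dimethoxybenzaldehyde | COc1cc(C=O)cc(Br)c1OC | starting material
2 | 3-bromo-4,5-dimethoxyphenyl formate | COc1cc(OC=O)cc(Br)c1OC | intermediate (not isolated)
3 | 3-bromo-4,5-dimethoxyphenol | COc1cc(O)cc(Br)c1OC | intermediate
4 | 1-bromo-2,3,5-trimethoxybenzene | COc1cc(OC)cc(Br)c1OC | intermediate
5 | 2,3,5-trimethoxyphenyllithium | COc1cc(OC)cc([Li])c1OC | intermediate (not isolated)
6 | dimethyl (2,3,5-trimethoxyphenyl)boronate | COc1cc(OC)cc(B(OC)OC)c1OC | intermediate (not isolated)
7 | 2,3,5-trimethoxyphenol | COc1cc(OC)cc(O)c1OC | intermediate
8 | 2-hydroxy-3,4,6-trimethoxybenzaldehyde | O=Cc1c(O)c(OC)c(OC)cc1OC | intermediate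
9 | 2-(hydroxymethyl)-3,5,6-trimethoxyphenol | OCc1c(O)c(OC)c(OC)cc1OC | intermediate
10 | 2,5-dimethoxybenzaldehyde | COc1ccc(OC)c(C=O)c1 | starting material
11 | 2-ethynyl-1,4-dimethoxybenzene | COc1ccc(OC)c(C#C)c1 | intermediate
12 | 2,3,5-trimethoxy-6-methylidenecyclohexa-2,4-dien-1-one | C=C1C(=O)C(OC)=C(OC)C=C1OC | intermediate (not isolated)
13 | 2-(2,5-dimethoxyphenyl)-5,7,8-trimethoxy-4H-chromene | COc1ccc(OC)c(c1)C1=CCc2c(OC)cc(OC)c(OC)c2O1 | intermediate
14 | 4-(tert-butylperoxy)-2-(2,5-dimethoxyphenyl)-5,7,8-trimethoxy-4H-chromene (racemic) | COc1ccc(OC)c(c1)C1=CC(OOC(C)(C)C)c2c(OC)cc(OC)c(OC)c2O1 | intermediate (not isolated)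
15 | 2-(2,5-dimethoxyphenyl)-5,7,8-trimethoxy-4H-chromen-4-one | COc1ccc(OC)c(-c2cc(=O)c3c(OC)cc(OC)c(OC)c3o2)c1 | intermediate
16 | 5-(dichloroboryloxy)-2-(2,5-dimethoxyphenyl)-7,8-dimethoxy-4H-chromen-4-one | COc1ccc(OC)c(-c2cc(=O)c3c(OB(Cl)Cl)cc(OC)c(OC)c3o2)c1 | intermediate (not isolated)
17 | 5-hydroxy-2-(2,5-dimethoxyphenyl)-7,8-dimethoxy-4H-chromen-4-one (5-hydroxy-7,8,2',5'-tetramethoxyflavone) | COc1ccc(OC)c(-c2cc(=O)c3c(O)cc(OC)c(OC)c3o2)c1 | target

## Step count and least certain steps

Total: 9 steps. Longest linear sequence: 8 steps (1 to 17 through steps 1–5, 7, 8 and 9); step 6 is a one-step branch.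

**Step 7 (key step).** The most likely failure is acid-driven intermolecular Friedel–Crafts alkylation. This includes self-condensation of 9 through its ring carbon para to the hydroxyl and benzylation of C6 of 13 or of ring B. Hydride transfer from C4 of 13 to the benzylic cation is a further loss. All of these compete because an arylalkyne is only a moderate π-nucleophile. The fallback forms the same two bonds without acid and with a stronger 2π partner. It sets out from 9. Commercial 1-(2,5-dimethoxyphenyl)ethan-1-one F1 would be converted with TBSOTf and Et3N into tert-butyl{[1-(2,5-dimethoxyphenyl)ethenyl]oxy}dimethylsilane F2. Heating 9 with F2 in toluene at 110–140 °C should generate 12 thermally and trap it in a [4+2] cycloaddition as racemic 2-[(tert-butyldimethylsilyl)oxy]-2-(2,5-dimethoxyphenyl)-5,7,8-trimethoxychromane F3. A catalytic amount of TsOH in warm toluene would then eliminate the silanol, and the route is rejoined at 13.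

**Step 8.** The delocalised C4/C2 radical, or the flavylium ion derived from it, may be trapped at C2 with opening of ring C. The electron-rich ring A may be degraded oxidatively, or the reaction may stall at peroxide 14. The fallback closes ring C at the ketone level by known ynone chemistry. It sets out from 8, which with MOMCl and i-Pr2NEt should give 3,4,6-trimethoxy-2-(methoxymethoxy)benzaldehyde F4. The lithium acetylide of 11 (n-BuLi, THF, −78 °C) would add to F4 to give racemic 3-(2,5-dimethoxyphenyl)-1-[3,4,6-trimethoxy-2-(methoxymethoxy)phenyl]prop-2-yn-1-ol F5. MnO2 in CH2Cl2 would oxidise F5 to 3-(2,5-dimethoxyphenyl)-1-[3,4,6-trimethoxy-2-(methoxymethoxy)phenyl]prop-2-yn-1-one F6. HCl in MeOH would remove the acetal, and the freed 3-(2,5-dimethoxyphenyl)-1-(2-hydroxy-3,4,6-trimethoxyphenyl)prop-2-yn-1-one F7 should cyclise under the same acid by 6-endo-dig oxa-Michael addition. The route is rejoined at 15.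

**Step 5.** Two processes threaten 9. One is over-reduction to the methylphenol: the phenoxide loses hydroxide and 12 captures hydride. The other is acid-triggered self-condensation during work-up or storage. The fallback avoids hydride and gives a storable masked form. It sets out from 7 and bypasses 8. PhB(OH)2, (CH2O)n and catalytic EtCO2H in refluxing toluene with water removal (boronate-templated ortho-hydroxymethylation) should give 5,7,8-trimethoxy-2-phenyl-4H-1,3,2-benzodioxaborinine F8. Exchange with propane-1,3-diol under neutral conditions would release the salicyl alcohol just before use, and the route is rejoined at 9.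

**Step 9.** A second methyl ether may be lost, most probably the one on C8, which is flanked by O1 and the C7 methoxyl, if temperature or stoichiometry drifts. The fallback accepts the double cleavage and corrects it. It sets out from 15, from which AlBr3 in MeCN should remove the C5 and C8 methyl groups to give 2-(2,5-dimethoxyphenyl)-5,8-dihydroxy-7-methoxy-4H-chromen-4-one F9. MeI (1 equiv) and K2CO3 in acetone under argon should then methylate only the C8 hydroxyl, because the C5 hydroxyl is held in the hydrogen bond to the C4 carbonyl. The route is rejoined at 17.

## Further compounds

F1 | step 7 | 1-(2,5-dimethoxyphenyl)ethan-1-one | CC(=O)c1cc(OC)ccc1OC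
F2 | step 7 | tert-butyl{[1-(2,5-dimethoxyphenyl)ethenyl]oxy}dimethylsilane | C=C(O[Si](C)(C)C(C)(C)C)c1cc(OC)ccc1OC
F3 | step 7 | 2-[(tert-butyldimethylsilyl)oxy]-2-(2,5-dimethoxyphenyl)-5,7,8-trimethoxychromane (racemic) | COc1ccc(OC)c(c1)C1(O[Si](C)(C)C(C)(C)C)CCc2c(OC)cc(OC)c(OC)c2O1
F4 | step 8 | 3,4,6-trimethoxy-2-(methoxymethoxy)benzaldehyde | COCOc1c(C=O)c(OC)cc(OC)c1OC
F5 | step 8 | 3-(2,5-dimethoxyphenyl)-1-[3,4,6-trimethoxy-2-(methoxymethoxy)phenyl]prop-2-yn-1-ol (racemic) | COCOc1c(C(O)C#Cc2cc(OC)ccc2OC)c(OC)cc(OC)c1OC
F6 | step 8 | 3-(2,5-dimethoxyphenyl)-1-[3,4,6-trimethoxy-2-(methoxymethoxy)phenyl]prop-2-yn-1-one | COCOc1c(C(=O)C#Cc2cc(OC)ccc2OC)c(OC)cc(OC)c1OC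
F7 | step 8 | 3-(2,5-dimethoxyphenyl)-1-(2-hydroxy-3,4,6-trimethoxyphenyl)prop-2-yn-1-one | COc1cc(OC)c(C(=O)C#Cc2cc(OC)ccc2OC)c(O)c1OC
F8 | step 5 | 5,7,8-trimethoxy-2-phenyl-4H-1,3,2-benzodioxaborinine | COc1cc(OC)c(OC)c2OB(OCc12)c1ccccc1
F9 | step 9 | 2-(2,5-dimethoxyphenyl)-5,8-dihydroxy-7-methoxy-4H-chromen-4-one | COc1ccc(OC)c(-c2cc(=O)c3c(O)cc(OC)c(O)c3o2)c1
A1 | alternative 1 | methyl 3-[6-(2,5-dimethoxyphenyl)-2-(methoxymethyl)-4-oxo-4H-pyran-3-yl]-3-oxopropanoate | COCC1=C(C(=O)CC(=O)OC)C(=O)C=C(O1)c1cc(OC)ccc1OC
A2 | alternative 1 | 2-(2,5-dimethoxyphenyl)-5,7-dihydroxy-8-methoxy-4H-chromen-4-one | COc1ccc(OC)c(-c2cc(=O)c3c(O)cc(O)c(OC)c3o2)c1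
A3 | alternative 2 | 1-(3,6-dihydroxy-2,4-dimethoxyphenyl)-3-(2,5-dimethoxyphenyl)propane-1,3-dione | COc1ccc(OC)c(c1)C(=O)CC(=O)c1c(O)cc(OC)c(O)c1OC
A4 | alternative 2 | 2-[3-(2,5-dimethoxyphenyl)-3-oxopropanoyl]-3,5-dimethoxycyclohexa-2,5-diene-1,4-dione | COc1ccc(OC)c(c1)C(=O)CC(=O)C1=C(OC)C(=O)C(OC)=CC1=O
A5 | alternative 2 | 2-(2,5-dimethoxyphenyl)-7-methoxy-4H-chromene-4,5,8-trione | COc1ccc(OC)c(c1)C1=CC(=O)C2=C(O1)C(=O)C(OC)=CC2=O
A6 | alternative 3 | methyl 3-(2,5-dimethoxyphenyl)prop-2-ynoate | COC(=O)C#Cc1cc(OC)ccc1OC
A7 | alternative 3 | (2Z)-3-(2,5-dimethoxyphenyl)-3-(2,3,5-trimethoxyphenoxy)prop-2-enoic acid | OC(=O)/C=C(\Oc1cc(OC)cc(OC)c1OC)c1cc(OC)ccc1OC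
A8 | alternative 3 | 2-(2,5-dimethoxyphenyl)-5,7,8-trimethoxy-4H-chromen-4-one (identical with 15) | COc1ccc(OC)c(-c2cc(=O)c3c(OC)cc(OC)c(OC)c3o2)c1
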